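The benzene ring of the coumarin (C4a, C5, C6, C7, C8, C8a) carries oxygen on four neighbouring carbons (C6, C7, C8, C8a) and one hydrogen (C5), and the route rests on disconnecting it. A Dötz benzannulation should assemble it in one operation from a trimethoxylated (alkenyl)(methoxy)carbene Cr(CO)5 complex (C6, C7, C8), one carbonyl ligand (C8a) and a terminal enynoate (C5, C4a). The Z-acrylate of the enynoate then closes the pyranone ring (O1–C2) on the new phenol. The precursor pair is pentacarbonyl[(2Z)-1,2,3-trimethoxyprop-2-en-1-ylidene]chromium and methyl (Z)-pent-2-en-4-ynoate. Cleavage of the 7-methyl ether and Mitsunobu coupling with a Sharpless-derived (2R,3R)-epoxy diol complete the target.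

Key step: step 5

Assumption: (Z)-1,2-dimethoxyethene is used as the single Z isomer; material containing the E isomer would be fractionated before the metalation.

Step 1
Reactants: 1 (Z)-1,2-dimethoxyethene; 2 hexacarbonylchromium
Product: 5 pentacarbonyl[(2Z)-1,2,3-trimethoxyprop-2-en-1-ylidene]chromium, via (Z)-(1,2-dimethoxyethenyl)lithium 3 (not isolated), via lithium pentacarbonyl(acyl)chromate 4 (not isolated)
Conditions: t-BuLi, THF, −78 to −40 °C; Cr(CO)6, THF, −78 °C to rt; then Me3OBF4, CH2Cl2, 0 °C
Reagents that add atoms: trimethyloxonium tetrafluoroborate, C[O+](C)C.F[B-](F)(F)F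
Why: The vinylic C–H next to oxygen of an enediol diether is removed by t-BuLi (the cyclic analogue 2-lithio-5,6-dihydro-1,4-dioxine is a standard reagent), the configurationally stable vinyllithium adds to a CO ligand and the acylchromate is O-methylated (Fischer carbene synthesis), so the Z geometry of 1 should be carried into 5.

Step 2
Reactants: 6 methyl propiolate
Product: 7 methyl (2Z)-3-iodoprop-2-enoate
Conditions: NaI, AcOH, 70 °C
Reagents that add atoms: sodium iodide, [Na+].[I-]
Why: Conjugate addition of iodide to the ynoate followed by anti protonation (hydroiodination) should give the Z-β-iodoacrylate under kinetic control.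

Step 3
Reactants: 7 methyl (2Z)-3-iodoprop-2-enoate; 8 ethynyltrimethylsilane
Product: 9 methyl (2Z)-5-(trimethylsilyl)pent-2-en-4-ynoate
Conditions: Pd(PPh3)2Cl2 (2 mol%), CuI (4 mol%), Et3N, THF, 0 °C to rt
Reagents that add atoms: none
Why: Sonogashira coupling proceeds with retention at the vinyl carbon, and the mild amine base at or below room temperature should leave the Z-alkene unisomerised.

Step 4
Reactants: 9 methyl (2Z)-5-(trimethylsilyl)pent-2-en-4-ynoate
Product: 10 methyl (2Z)-pent-2-en-4-ynoate
Conditions: TBAF, AcOH, THF, 0 °C; product kept as a solution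
Reagents that add atoms: none
Why: Fluoride-induced protodesilylation of the alkynylsilane, buffered with acetic acid so that neither conjugate addition to the enynoate nor Z to E isomerisation should occur; the volatile enyne is not concentrated to dryness.

Step 5
Reactants: 5 pentacarbonyl[(2Z)-1,2,3-trimethoxyprop-2-en-1-ylidene]chromium; 10 methyl (2Z)-pent-2-en-4-ynoate
Product: 12 6,7,8-trimethoxy-2H-chromen-2-one, via methyl (Z)-2-hydroxy-3,4,5-trimethoxycinnamate 11 (not isolated)
Conditions: 10 (1.5 equiv), THF (0.05 M), 55 °C, Ar; then air, rt; then PhMe, 80 °C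
Reagents that add atoms: none
Why: Proposed new method: heat expels one CO from 5, alkyne 10 binds and inserts into the Cr=C bond with its CH terminus joined to the carbene carbon (C5–C6), and CO then inserts at the internal alkyne carbon (C4a–C8a) to give a dienylketene held on Cr(CO)3. The benzene ring closes by thermal 6π-electrocyclisation of this dienylketene, the ketene carbon bonding to the methoxy-bearing vinyl terminus (C8–C8a), and enolisation of the cyclohexadienone gives phenol 11, freed from Cr(CO)3 by air. The pyranone ring closes by 6-exo-trig acyl substitution of the C8a hydroxyl on the cis ester with loss of methanol (O1–C2). The closest known reaction type is the Dötz benzannulation of alkenyl(alkoxy)carbene Cr(CO)5 complexes with terminal alkynes to 4-alkoxyphenols; a 1,2-dioxygenated vinyl group on the carbene and lactonisation of an enynoate in the same flask are not documented. The step needs regioselective insertion, secured by the terminal alkyne (its only substituent ends up next to the CO-derived carbon for steric reasons), and CO insertion in preference to five-ring closure, favoured by the alkoxy (not amino) donor on the carbene carbon and by THF as donor solvent. No stereocentre is formed; the Z-alkene of 10 is not touched by the metal and keeps the ester next to the phenol.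

Step 6
Reactants: 12 6,7,8-trimethoxy-2H-chromen-2-one
Product: 13 7-hydroxy-6,8-dimethoxy-2H-chromen-2-one
Conditions: AlCl3 (3 equiv), CH2Cl2, 0 °C to rt; then 1 M HCl
Reagents that add atoms: none
Why: Lewis-acid O-demethylation should select the 7-methoxy group, which is twisted out of the ring plane by two ortho neighbours and is the only one conjugated through C4a–C4=C3 with the lactone carbonyl, as in the 4-O-demethylation of 3,4,5-trimethoxybenzoyl compounds.

Step 7
Reactants: 14 geraniol
Product: 15 [(2R,3R)-3-methyl-3-(4-methylpent-3-en-1-yl)oxiran-2-yl]methanol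
Conditions: Ti(OiPr)4 (5 mol%), D-(−)-diethyl tartrate (7.5 mol%), t-BuOOH, 4 Å MS, CH2Cl2, −20 °C
Reagents that add atoms: tert-butyl hydroperoxide, CC(C)(C)OO
Why: Sharpless asymmetric epoxidation, in which the catalyst formed from Ti(OiPr)4 and D-(−)-diethyl tartrate delivers oxygen to one face of the hydroxyl-bound E-alkene and so sets both C2 and C3 as R (L-(+)-tartrate gives the 2S,3S enantiomer); the trans relationship follows from the E geometry and the remote alkene is not touched.

Step 8
Reactants: 15 [(2R,3R)-3-methyl-3-(4-methylpent-3-en-1-yl)oxiran-2-yl]methanol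
Product: 17 [(2R,3R)-3-[(2E)-4-hydroxy-4-methylpent-2-en-1-yl]-3-methyloxiran-2-yl]methanol, via tertiary allylic hydroperoxide 16 (not isolated)
Conditions: O2, hν (white LED), tetraphenylporphyrin (cat.), CH2Cl2 with 1% pyridine, 0 °C; then PPh3, 0 °C to rt; chromatography
Reagents that add atoms: dioxygen, O=O
Why: Schenck ene reaction at the only remaining alkene, where hydrogen abstraction from the allylic CH2 gives the tertiary hydroperoxide with a new E-alkene, PPh3 reduces the O–O bond without touching the epoxide, and the regioisomeric secondary allylic alcohol (abstraction from a methyl group) is expected in comparable amount and is removed by chromatography.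

Step 9
Reactants: 13 7-hydroxy-6,8-dimethoxy-2H-chromen-2-one; 17 [(2R,3R)-3-[(2E)-4-hydroxy-4-methylpent-2-en-1-yl]-3-methyloxiran-2-yl]methanol
Product: 18 7-{[(2R,3R)-3-[(2E)-4-hydroxy-4-methylpent-2-en-1-yl]-3-methyloxiran-2-yl]methoxy}-6,8-dimethoxy-2H-chromen-2-one
Conditions: PPh3, DIAD, THF, 0 °C to rt
Reagents that add atoms: none
Why: Mitsunobu etherification, in which the acidic 7-hydroxyl displaces the oxyphosphonium group of the primary alcohol by SN2 at CH2, so both epoxide stereocentres are untouched and the tertiary alcohol stays unactivated.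

Compound list
1 | (Z)-1,2-dimethoxyethene | CO/C=C\OC | starting material
2 | hexacarbonylchromium | O=C=[Cr](=C=O)(=C=O)(=C=O)(=C=O)=C=O | starting material
3 | (Z)-(1,2-dimethoxyethenyl)lithium | CO/C=C(\OC)[Li] | intermediate
4 | lithium pentacarbonyl[(2Z)-2,3-dimethoxy-1-oxidoprop-2-en-1-ylidene]chromate | [Li+].CO/C=C(\OC)C([O-])=[Cr](=C=O)(=C=O)(=C=O)(=C=O)=C=O | intermediate
5 | pentacarbonyl[(2Z)-1,2,3-trimethoxyprop-2-en-1-ylidene]chromium | CO/C=C(\OC)C(OC)=[Cr](=C=O)(=C=O)(=C=O)(=C=O)=C=O | intermediate
6 | methyl propiolate | C#CC(=O)OC | starting material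
7 | methyl (2Z)-3-iodoprop-2-enoate | COC(=O)/C=C\I | intermediate
8 | ethynyltrimethylsilane | C#C[Si](C)(C)C | starting material
9 | methyl (2Z)-5-(trimethylsilyl)pent-2-en-4-ynoate | COC(=O)/C=C\C#C[Si](C)(C)C | intermediate
10 | methyl (2Z)-pent-2-en-4-ynoate | C#C/C=C\C(=O)OC | intermediate
11 | methyl (2Z)-3-(2-hydroxy-3,4,5-trimethoxyphenyl)prop-2-enoate | COC(=O)/C=C\c1cc(OC)c(OC)c(OC)c1O | intermediate
12 | 6,7,8-trimethoxy-2H-chromen-2-one | COc1cc2ccc(=O)oc2c(OC)c1OC | intermediate
13 | 7-hydroxy-6,8-dimethoxy-2H-chromen-2-one | COc1cc2ccc(=O)oc2c(OC)c1O | intermediate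
14 | geraniol, (2E)-3,7-dimethylocta-2,6-dien-1-ol | CC(C)=CCC/C(C)=C/CO | starting material
15 | [(2R,3R)-3-methyl-3-(4-methylpent-3-en-1-yl)oxiran-2-yl]methanol | OC[C@H]1O[C@]1(C)CCC=C(C)C | intermediate
16 | [(2R,3R)-3-[(2E)-4-hydroperoxy-4-methylpent-2-en-1-yl]-3-methyloxiran-2-yl]methanol | OC[C@H]1O[C@]1(C)C/C=C/C(C)(C)OO | intermediate
17 | [(2R,3R)-3-[(2E)-4-hydroxy-4-methylpent-2-en-1-yl]-3-methyloxiran-2-yl]methanol | OC[C@H]1O[C@]1(C)C/C=C/C(C)(C)O | intermediate
18 | 7-{[(2R,3R)-3-[(2E)-4-hydroxy-4-methylpent-2-en-1-yl]-3-methyloxiran-2-yl]methoxy}-6,8-dimethoxy-2H-chromen-2-one | COc1cc2ccc(=O)oc2c(OC)c1OC[C@H]1O[C@]1(C)C/C=C/C(C)(C)O | target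

Total step count: 9
Longest linear sequence: 6 steps (steps 2, 3, 4, 5, 6 and 9, from methyl propiolate 6)

Steps most likely to fail

1. Step 5 (the step that carries the new-method label). After alkyne insertion the vinylcarbene intermediate may close to a five-membered ring without taking up CO, because the β-methoxy donor makes the carbene less electrophilic. The electron-poor enynoate may also insert slowly or oligomerise, and the electron-rich phenol may be oxidised during decomplexation before it lactonises. The fallback uses known chemistry, sets out from methyl propiolate 6 and comes back to the route at coumarin 12. Palladium-catalysed hydroarylation of 6 with 2,3,4-trimethoxyphenol F1 (Pd(OAc)2 cat., NaOAc, HCO2H, rt) should add the only free position ortho to the hydroxyl, which is also para to the 3-methoxy group, across the alkyne. This gives the Z-cinnamate 11, which lactonises in the same flask to 12.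

2. Step 1. The vinyllithium carries lithium trans to the β-methoxy group and may lose lithium methoxide by anti-elimination before Cr(CO)6 captures it; metalation may also be incomplete. The fallback reverses the polarity of the assembly, sets out from 1 and 2 and comes back at carbene complex 5. Enol ether 1 is C-acylated with oxalyl chloride to (3Z)-3,4-dimethoxy-2-oxobut-3-enoyl chloride F2, which loses CO on heating (about 120 °C) to give (2Z)-2,3-dimethoxyprop-2-enoyl chloride F3. In parallel, 2 is reduced with potassium graphite (KC8, THF, −78 °C) to dipotassium pentacarbonylchromate F4 (K2[Cr(CO)5]). Acylation of F4 with F3 gives potassium pentacarbonyl[(2Z)-2,3-dimethoxy-1-oxidoprop-2-en-1-ylidene]chromate F5, and O-methylation with Me3OBF4 gives 5.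

3. Step 6. Site selectivity may be poor: the 8- or 6-methoxy group may be cleaved in competition, or a second demethylation may follow through chelation of the first phenoxide to AlCl3. The fallback replaces Lewis-acid activation by nucleophilic dealkylation, sets out from 12 and comes back at 13. With LiCl in DMF at 140–150 °C, chloride attacks by SN2 the methyl group whose aryloxide is the best leaving group. That is the 7-oxide, the only one conjugated with the lactone carbonyl, as in the para-selective dealkylation of 3,4,5-trimethoxybenzaldehyde. Acidification then gives 13; no new compound is made.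

Further compounds
F1 | step 5 | 2,3,4-trimethoxyphenol | COc1ccc(O)c(OC)c1OC
F2 | step 1 | (3Z)-3,4-dimethoxy-2-oxobut-3-enoyl chloride | CO/C=C(\OC)C(=O)C(Cl)=O
F3 | step 1 | (2Z)-2,3-dimethoxyprop-2-enoyl chloride | CO/C=C(\OC)C(Cl)=O
F4 | step 1 | dipotassium pentacarbonylchromate | [K+].[K+].O=C=[Cr-2](=C=O)(=C=O)(=C=O)=C=O
F5 | step 1 | potassium pentacarbonyl[(2Z)-2,3-dimethoxy-1-oxidoprop-2-en-1-ylidene]chromate | [K+].CO/C=C(\OC)C([O-])=[Cr](=C=O)(=C=O)(=C=O)(=C=O)=C=O
F0 | step 6 | none | none
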